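**Retrosynthetic overview** (prostanoid numbering: C1 = ester carbon, C8/C12 = ring stereocentres, C4 = side-chain carbinol)
1. Target ⇐ double acetylation of the C4,C12-diol.
2. Key bond C7–C8 ⇐ radical addition of the ring C8 α-keto radical (from an α-xanthyl ketone) to a (4S,5S)-vinyl epoxide; radical opening of the epoxide gives the 5E alkene and the C4 carbinol in the same event and sets C8.
3. α-Xanthyl hydroxy-enone ⇐ (S)-4-hydroxy-4-[(Z)-octenyl]cyclopentenone ⇐ (R)-4-silyloxycyclopentenone + oct-2-yne (1,2-addition anti to OTBS sets C12; Lindlar; desilylation; allylic oxidation).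
4. Vinyl epoxide ⇐ Shi epoxidation of methyl (E)-hepta-4,6-dienoate ⇐ Johnson–Claisen rearrangement of penta-1,4-dien-3-ol with trimethyl orthoacetate.
5. Rings: the five-membered carbocycle is bought and never opened; the only ring made is the oxirane (step 7), which is opened again in the key step (step 8).

Assumption: the silyl ether of (R)-4-hydroxycyclopent-2-enone and the L-fructose-derived Shi ketone are taken as commercial; the α-xanthyl ketone is drawn as its major epimer (both epimers give the same radical).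

**Step 1**
Reactants: 1 oct-2-yne; 2 (4R)-4-[(tert-butyldimethylsilyl)oxy]cyclopent-2-en-1-one
Product: 5 (1S,4R)-4-[(tert-butyldimethylsilyl)oxy]-1-(oct-2-yn-1-yl)cyclopent-2-en-1-ol, via oct-2-ynyllithium 3 (not isolated), via allenyltitanium reagent 4 (not isolated)
Conditions: 1 (1.4 equiv), n-BuLi (1.3 equiv), TMEDA, THF, −20 to 0 °C; ClTi(OiPr)3 (1.4 equiv), −78 °C; then 2, −78 to −30 °C; H2O/aq. NH4Cl work-up
Reagents that add atoms: none
Why: Propargylic lithiation of the alkyne methyl group and transmetalation give an allenyltitanium that adds to the ketone through a cyclic SE2′ transition state (titanium-mediated propargylation), so the homopropargylic oct-2-ynyl carbinol forms 1,2-selectively on the face anti to the OTBS group, which sets the tertiary carbinol centre as 1S (OH cis to OTBS).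

**Step 2**
Reactants: 5 (1S,4R)-4-[(tert-butyldimethylsilyl)oxy]-1-(oct-2-yn-1-yl)cyclopent-2-en-1-ol
Product: 6 (1S,4R)-4-[(tert-butyldimethylsilyl)oxy]-1-[(2Z)-oct-2-en-1-yl]cyclopent-2-en-1-ol
Conditions: H2 (1 atm), Pd/CaCO3 poisoned with Pb(OAc)2, quinoline, EtOAc, 20 °C, stopped after 1 equiv H2
Reagents that add atoms: none
Why: Lindlar semihydrogenation delivers H2 syn to the alkyne on lead-poisoned palladium to give only the (Z)-alkene, while the hindered, allylically oxygenated ring alkene and both stereocentres are untouched.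

**Step 3**
Reactants: 6 (1S,4R)-4-[(tert-butyldimethylsilyl)oxy]-1-[(2Z)-oct-2-en-1-yl]cyclopent-2-en-1-ol
Product: 7 (1S,4R)-1-[(2Z)-oct-2-en-1-yl]cyclopent-2-ene-1,4-diol
Conditions: Bu4NF (1.2 equiv), THF, 0 to 20 °C; H2O work-up
Reagents that add atoms: none
Why: Fluoride-mediated desilylation cleaves the Si–O bond of the secondary TBS ether under non-acidic conditions that leave the ionisation-prone tertiary allylic alcohol and both stereocentres intact.

**Step 4**
Reactants: 7 (1S,4R)-1-[(2Z)-oct-2-en-1-yl]cyclopent-2-ene-1,4-diol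
Product: 8 (4S)-4-hydroxy-4-[(2Z)-oct-2-en-1-yl]cyclopent-2-en-1-one
Conditions: MnO2 (activated, 15 equiv), CH2Cl2, 20 °C
Reagents that add atoms: none
Why: MnO2 allylic oxidation converts only the secondary allylic alcohol into the enone, the tertiary carbinol cannot be oxidised, and the neutral heterogeneous medium avoids retro-aldol ring opening, so the tertiary stereocentre (now 4S) is preserved.

**Step 5**
Reactants: 8 (4S)-4-hydroxy-4-[(2Z)-oct-2-en-1-yl]cyclopent-2-en-1-one
Product: 10 O-ethyl S-[(1R,5R)-5-hydroxy-5-[(2Z)-oct-2-en-1-yl]-2-oxocyclopent-3-en-1-yl] carbonodithioate, via dilithium alkoxide enolate 9 (not isolated)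
Conditions: LiN(SiMe3)2 (2.2 equiv), THF, −78 °C; (EtOC(S)S)2 (1.1 equiv), −78 °C; AcOH quench at −78 °C
Reagents that add atoms: bis(ethoxythiocarbonyl) disulfide, CCOC(=S)SSC(=S)OCC
Why: Two equivalents of amide base give the alkoxide/α′-enolate dianion (C5 is the only enolisable position), which is sulfenylated by the disulfide in a Trost-type enolate sulfenylation with the xanthate entering mainly anti to the octenyl chain, and the new C–S centre is of no consequence because it becomes a planar radical in step 8.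

**Step 6**
Reactants: 11 penta-1,4-dien-3-ol; 12 trimethyl orthoacetate
Product: 15 methyl (4E)-hepta-4,6-dienoate, via mixed orthoester 13 (not isolated), via ketene acetal 14 (not isolated)
Conditions: 12 (4 equiv), EtCO2H (5 mol%), toluene, 110–120 °C, MeOH distilled off
Reagents that add atoms: none
Why: Johnson–Claisen rearrangement, in which acid-catalysed exchange gives the mixed orthoester and then the ketene acetal, whose chair [3,3]-sigmatropic shift with the second vinyl group equatorial delivers the (4E)-dienoate.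

**Step 7**
Reactants: 15 methyl (4E)-hepta-4,6-dienoate
Product: 16 methyl 3-[(2S,3S)-3-ethenyloxiran-2-yl]propanoate
Conditions: L-fructose-derived Shi ketone (30 mol%), KHSO5 (as 2KHSO5·KHSO4·K2SO4, 1.4 equiv), K2CO3, Bu4NHSO4 (cat.), Na2B4O7/Na2EDTA buffer (pH 10.5), MeCN–CH2(OMe)2–H2O, 0 °C
Reagents that add atoms: potassium peroxymonosulfate, [K+].[O-]S(=O)(=O)OO
Why: Shi asymmetric epoxidation, in which the chiral dioxirane epoxidises only the more electron-rich trans-disubstituted alkene of the diene through the spiro transition state, and the L-fructose-derived ketone gives the (S,S)-epoxide (mirror image of the (R,R) series that the D-fructose ketone gives with trans-alkenes), which fixes the future C4 centre.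

**Step 8**
Reactants: 10 O-ethyl S-[(1R,5R)-5-hydroxy-5-[(2Z)-oct-2-en-1-yl]-2-oxocyclopent-3-en-1-yl] carbonodithioate; 16 methyl 3-[(2S,3S)-3-ethenyloxiran-2-yl]propanoate
Product: 18 methyl (4S,5E)-4-hydroxy-7-[(1R,5R)-5-hydroxy-5-[(2Z)-oct-2-en-1-yl]-2-oxocyclopent-3-en-1-yl]hept-5-enoate, via diethylborinate 17 (not isolated)
Conditions: 16 (3 equiv), Et3B (1 M in hexane, 2 equiv over 4 h), slow air bleed, CH2Cl2 (0.3 M), 20 °C; then MeOH, evaporate below 25 °C; crude 18 used at once
Reagents that add atoms: none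
Why: Xanthate-transfer radical addition to a vinyl epoxide with Et3B as chain carrier (Zard-type radical allylation), in which an ethyl radical releases the ring α-keto radical from the xanthate, this adds to the CH2 terminus of the vinyl epoxide on the ring face anti to the octenyl chain (setting the new ring centre R, side chain cis to OH, also the thermodynamically preferred epimer), the oxiranylmethyl radical opens by C–O scission through the s-trans conformer to the (E)-allylic alkoxy radical with the distal C–O stereocentre (4S) carried over untouched, and Et3B traps the alkoxy radical as the borinate while releasing the next ethyl radical.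

**Step 9**
Reactants: 18 methyl (4S,5E)-4-hydroxy-7-[(1R,5R)-5-hydroxy-5-[(2Z)-oct-2-en-1-yl]-2-oxocyclopent-3-en-1-yl]hept-5-enoate
Product: 19 methyl (4S,5E)-4-(acetyloxy)-7-[(1R,5R)-5-(acetyloxy)-5-[(2Z)-oct-2-en-1-yl]-2-oxocyclopent-3-en-1-yl]hept-5-enoate
Conditions: Ac2O (6 equiv), DMAP (0.3 equiv), pyridine, CH2Cl2, 0 to 20 °C, 24 h
Reagents that add atoms: acetic anhydride, CC(=O)OC(C)=O
Why: DMAP-catalysed acylation (Steglich-type acetylation) esterifies the secondary alcohol within minutes, which forestalls γ-lactonisation onto the methyl ester, and then the hindered tertiary alcohol, while pyridine is too weak a base to enolise the ketone and eliminate the β-acetoxy group, so no stereocentre is touched.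

**Compound list**
1 | oct-2-yne | CC#CCCCCC | starting material
2 | (4R)-4-[(tert-butyldimethylsilyl)oxy]cyclopent-2-en-1-one | O=C1C=C[C@H](O[Si](C)(C)C(C)(C)C)C1 | starting material
3 | oct-2-yn-1-yllithium | [Li]CC#CCCCCC | intermediate
4 | (octa-1,2-dien-3-yl)tris(propan-2-olato)titanium | CCCCCC(=C=C)[Ti](OC(C)C)(OC(C)C)OC(C)C | intermediate
5 | (1S,4R)-4-[(tert-butyldimethylsilyl)oxy]-1-(oct-2-yn-1-yl)cyclopent-2-en-1-ol | CCCCCC#CC[C@@]1(O)C=C[C@H](O[Si](C)(C)C(C)(C)C)C1 | intermediate
6 | (1S,4R)-4-[(tert-butyldimethylsilyl)oxy]-1-[(2Z)-oct-2-en-1-yl]cyclopent-2-en-1-ol | CCCCC/C=C\C[C@@]1(O)C=C[C@H](O[Si](C)(C)C(C)(C)C)C1 | intermediate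
7 | (1S,4R)-1-[(2Z)-oct-2-en-1-yl]cyclopent-2-ene-1,4-diol | CCCCC/C=C\C[C@@]1(O)C=C[C@H](O)C1 | intermediate
8 | (4S)-4-hydroxy-4-[(2Z)-oct-2-en-1-yl]cyclopent-2-en-1-one | CCCCC/C=C\C[C@@]1(O)C=CC(=O)C1 | intermediate
9 | dilithium (5R)-5-[(2Z)-oct-2-en-1-yl]cyclopenta-1,3-diene-2,5-bis(olate) | CCCCC/C=C\C[C@@]1(O[Li])C=CC(O[Li])=C1 | intermediate
10 | O-ethyl S-[(1R,5R)-5-hydroxy-5-[(2Z)-oct-2-en-1-yl]-2-oxocyclopent-3-en-1-yl] carbonodithioate (major epimer) | CCCCC/C=C\C[C@@]1(O)C=CC(=O)[C@@H]1SC(=S)OCC | intermediate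
11 | penta-1,4-dien-3-ol | C=CC(O)C=C | starting material
12 | trimethyl orthoacetate (1,1,1-trimethoxyethane) | CC(OC)(OC)OC | starting material
13 | 3-(1,1-dimethoxyethoxy)penta-1,4-diene | CC(OC)(OC)OC(C=C)C=C | intermediate
14 | 3-[(1-methoxyethenyl)oxy]penta-1,4-diene | C=C(OC)OC(C=C)C=C | intermediate
15 | methyl (4E)-hepta-4,6-dienoate | C=C/C=C/CCC(=O)OC | intermediate
16 | methyl 3-[(2S,3S)-3-ethenyloxiran-2-yl]propanoate | C=C[C@@H]1O[C@H]1CCC(=O)OC | intermediate
17 | methyl (4S,5E)-4-[(diethylboranyl)oxy]-7-[(1R,5R)-5-hydroxy-5-[(2Z)-oct-2-en-1-yl]-2-oxocyclopent-3-en-1-yl]hept-5-enoate | CCCCC/C=C\C[C@@]1(O)C=CC(=O)[C@@H]1C/C=C/[C@H](CCC(=O)OC)OB(CC)CC | intermediate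
18 | methyl (4S,5E)-4-hydroxy-7-[(1R,5R)-5-hydroxy-5-[(2Z)-oct-2-en-1-yl]-2-oxocyclopent-3-en-1-yl]hept-5-enoate | CCCCC/C=C\C[C@@]1(O)C=CC(=O)[C@@H]1C/C=C/[C@H](CCC(=O)OC)O | intermediate
19 | methyl (4S,5E)-4-(acetyloxy)-7-[(1R,5R)-5-(acetyloxy)-5-[(2Z)-oct-2-en-1-yl]-2-oxocyclopent-3-en-1-yl]hept-5-enoate | CCCCC/C=C\C[C@@]1(OC(C)=O)C=CC(=O)[C@@H]1C/C=C/[C@H](CCC(=O)OC)OC(C)=O | target

**Totals**
Total step count: 9. Longest linear sequence: 7 (steps 1, 2, 3, 4, 5, 8, 9); steps 6 and 7 form the two-step side branch.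

**Three steps most likely to fail**

Step 8 (radical coupling). Three things can go wrong: Et3B may capture the α-keto radical as a boron enolate (this returns 8, which can be recycled), the epoxide opening may give some 5Z isomer (to be removed on AgNO3-impregnated silica), and the facial selectivity at the ring carbon may be modest. The fallback replaces the one-step epoxide relay by radical allylation followed by olefin cross-metathesis; it sets out from 10 and comes back to the route at 19. Keck radical allylation of 10 with Bu3SnCH2CH=CH2 and AIBN in benzene at 80 °C gives (4R,5R)-4-hydroxy-4-[(2Z)-oct-2-en-1-yl]-5-(prop-2-en-1-yl)cyclopent-2-en-1-one F1, the allyl group entering anti to the octenyl chain. Cross-metathesis of F1 with methyl (4S)-4-(acetyloxy)hex-5-enoate F2 (3 equiv; made from methyl 4-oxobutanoate by Zn(CH=CH2)2 addition under a chiral amino-alcohol catalyst with Ac2O quench) using the second-generation Grubbs catalyst RuCl2(H2IMes)(PCy3)(=CHPh) in CH2Cl2 at 40 °C gives the (5E)-monoacetate methyl (4S,5E)-4-(acetyloxy)-7-[(1R,5R)-5-hydroxy-5-[(2Z)-oct-2-en-1-yl]-2-oxocyclopent-3-en-1-yl]hept-5-enoate F3. Acetylation of the tertiary alcohol of F3 under the conditions of step 9 gives 19. The internal Z-alkene could take part in the metathesis, so the reaction is stopped at partial conversion.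

Step 5 (α′-xanthylation of the dianion). The lithium alkoxide next to the new xanthate may attack the thiocarbonyl, the dianion may undergo retro-aldol opening (which would erode the tertiary centre), or the enolate may react sluggishly with the disulfide. The fallback replaces enolate sulfenylation by silyl-enol-ether halogenation and SN2 displacement with the alcohol masked; it sets out from 8 and comes back to the route at 10. Treatment of 8 with Me3SiOSO2CF3 (2.5 equiv) and Et3N in CH2Cl2 (−78 to 0 °C) gives (1R)-1-[(2Z)-oct-2-en-1-yl]-1,3-bis[(trimethylsilyl)oxy]cyclopenta-2,4-diene F4. NBS in THF at −78 °C gives (4R)-5-bromo-4-[(2Z)-oct-2-en-1-yl]-4-[(trimethylsilyl)oxy]cyclopent-2-en-1-one F5 (C5 epimers). KSC(S)OEt in acetone at 0 °C gives O-ethyl S-[(5R)-5-[(2Z)-oct-2-en-1-yl]-2-oxo-5-[(trimethylsilyl)oxy]cyclopent-3-en-1-yl] carbonodithioate F6 (C1 epimers). Citric acid in MeOH removes the silyl ether to give 10.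

Step 1 (propargylation). Lithiation may not be fully selective for the methyl group, and some allenyl carbinol may form if the titanium reagent reacts through its propargyl form. The fallback builds the Z-alkene by olefination instead of by alkyne addition and semihydrogenation; it sets out from 2 and comes back to the route at 6, bypassing steps 1 and 2. LiCH2CO2Et (from EtOAc and LiN(iPr)2, THF, −78 °C) adds 1,2 to 2 anti to the silyloxy group to give ethyl [(1R,4R)-4-[(tert-butyldimethylsilyl)oxy]-1-hydroxycyclopent-2-en-1-yl]acetate F7. Reduction with i-Bu2AlH (2.2 equiv, CH2Cl2, −78 °C) gives [(1R,4R)-4-[(tert-butyldimethylsilyl)oxy]-1-hydroxycyclopent-2-en-1-yl]acetaldehyde F8. Salt-free Wittig olefination of F8 with hexyltriphenylphosphonium bromide and NaN(SiMe3)2 (THF, −78 to 0 °C) gives 6 directly.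

**Further compounds**
F1 | step 8 | (4R,5R)-4-hydroxy-4-[(2Z)-oct-2-en-1-yl]-5-(prop-2-en-1-yl)cyclopent-2-en-1-one | CCCCC/C=C\C[C@@]1(O)C=CC(=O)[C@@H]1CC=C
F2 | step 8 | methyl (4S)-4-(acetyloxy)hex-5-enoate | C=C[C@H](CCC(=O)OC)OC(C)=O
F3 | step 8 | methyl (4S,5E)-4-(acetyloxy)-7-[(1R,5R)-5-hydroxy-5-[(2Z)-oct-2-en-1-yl]-2-oxocyclopent-3-en-1-yl]hept-5-enoate | CCCCC/C=C\C[C@@]1(O)C=CC(=O)[C@@H]1C/C=C/[C@H](CCC(=O)OC)OC(C)=O
F4 | step 5 | (1R)-1-[(2Z)-oct-2-en-1-yl]-1,3-bis[(trimethylsilyl)oxy]cyclopenta-2,4-diene | CCCCC/C=C\C[C@@]1(O[Si](C)(C)C)C=CC(O[Si](C)(C)C)=C1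
F5 | step 5 | (4R)-5-bromo-4-[(2Z)-oct-2-en-1-yl]-4-[(trimethylsilyl)oxy]cyclopent-2-en-1-one (C5 epimers) | CCCCC/C=C\C[C@@]1(O[Si](C)(C)C)C=CC(=O)C1Br
F6 | step 5 | O-ethyl S-[(5R)-5-[(2Z)-oct-2-en-1-yl]-2-oxo-5-[(trimethylsilyl)oxy]cyclopent-3-en-1-yl] carbonodithioate (C1 epimers) | CCCCC/C=C\C[C@@]1(O[Si](C)(C)C)C=CC(=O)C1SC(=S)OCC
F7 | step 1 | ethyl [(1R,4R)-4-[(tert-butyldimethylsilyl)oxy]-1-hydroxycyclopent-2-en-1-yl]acetate | CCOC(=O)C[C@@]1(O)C=C[C@H](O[Si](C)(C)C(C)(C)C)C1
F8 | step 1 | [(1R,4R)-4-[(tert-butyldimethylsilyl)oxy]-1-hydroxycyclopent-2-en-1-yl]acetaldehyde | O=CC[C@@]1(O)C=C[C@H](O[Si](C)(C)C(C)(C)C)C1
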